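**Remarks on the chemistry (assumptions)**

- Atom labels follow the elemane skeleton. The ring is C5–C6–C7–C8–C9–C10. C10 carries methyl C14 and vinyl C1=C2; C5 carries C4(=C3H2)–C15H2OH; C6 carries the lactone oxygen O6; C7 carries C11(=C13H2)–C12(=O); C8 carries the acyloxy oxygen O8; C9 is CH2.
- The sense of induction of the two external chiral controllers (catalyst in step 2, boron reagent in step 9) is assigned by analogy with simple aldehydes and allyl esters and has not been verified for these substrates. Both are available in either enantiomeric form; the enantiomer meant is the one that gives 4 and 13.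

## The problem

The target 25 is a cyclohexane with five stereocentres: C5, C6, C7, C8 are contiguous and the quaternary C10 sits next to C5. A trans-fused α-methylene-γ-butyrolactone spans C6–C7. The quaternary C10 (methyl, vinyl) beside the tertiary C5 forms a 1,5-diene (C2=C1–C10–C5–C4=C3) that no alkylation can build, and it must be set in the absolute sense. C8 is insulated from C10 by C9H2, so an acyclic relay between them is weak. In the ring chair, however, every substituent is equatorial except C14, so a chair-controlled ring closure can set C6 and C7 from C5, C8 and C10. O6 and O8 are both trans to C11 on C7 and must be told apart: one is lactonised, the other acylated. The feature that makes the key step possible is the array O6–C6–C7–C11(=C13H2)–C12 inside ring C5–C10: a homoallylic alcohol with a 1,1-disubstituted alkene, the retron of a type-1 carbonyl-ene closure of the C6–C7 bond. The methylene lactone (Michael acceptor), the β-hydroxy ester (β-elimination, α-epimerisation, acyl shift) and the allylic alcohol rule out strong base, nucleophiles and heat late in the route.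

## Retrosynthesis

**C8–O acyl bond (25 ⇒ 24 ⇒ 20 + 23).** The (2R)-3-hydroxy-2-methylpropanoate is the most fragile part and goes on last, from Roche-ester-derived acid 23 (from 21 via 22). This cut also lets O8 stay a silyl ether while the lactone is closed, so the lactone can only form on O6. Precursor 20 already has all five ring stereocentres.

**Lactone C12–O6 and the oxidation level of C12 (20 ⇐ 19 ⇐ 17 ⇐ 16).** The lactone carbonyl is read as the methyl of an isopropenyl group on C7 next to a free C6 hydroxyl: allylic hydroxylation gives 17, oxidative lactonisation (via lactol 18) gives 19. Carrying C12 as an acrylate instead would deactivate the alkene that must act as ene donor and expose a Michael acceptor to every C–C bond-forming step.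

**C6–C7, the key cut (16 ⇐ 15).** Opening the carbonyl-ene retron gives acyclic aldehyde 15, which has three stereocentres instead of five, no ring, and a plain prenyl terminus. The forward reaction must close through the chair with O6 equatorial and must choose the trisubstituted alkene among three alkenes. The mirror retron through O8 (cut C7–C8) was weighed against it: an aldehyde on C8 could reach the C3=C4 alkene through a six-membered transition state, whereas from C6 it can reach C3 only through a four-membered one.

**C5–C10 (15 ⇐ 14 ⇐ 13 ⇐ 11 ⇐ 6 + 10).** The quaternary/tertiary pair with its two alkenes is the retron of an ester-enolate Claisen rearrangement. C2–O is cleaved, C5–C10 is formed, the vinyl group C1=C2 is created, and the carboxyl carbon is exactly C6, the carbon needed as the aldehyde (via alcohol 14). Alkylation is not an option at a tertiary centre. Precursor 11 is an ester of two fragments with a single stereocentre; the rearrangement (via boron ketene acetal 12) must control enolate geometry, chair and face.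

**C8–C9 and the fragments (6 ⇐ 5 ⇐ 4 ⇐ 2 + 3; 10 ⇐ 9 ⇐ 8 ⇐ 7).** Fragment 6 is a 5-oxygenated geraniol. Its C8–C9 bond is a vinylogous aldol bond between prenal 3 and the silyl dienolate 2 of methyl senecioate 1, and this step sets C8. Fragment 10 comes from itaconic acid monoester 7 by reduction of the free acid (8), silylation (9) and hydrolysis. The fifteen skeletal carbons are thus three five-carbon isoprenoid units at different oxidation levels: 3 (C7, C8, C11, C12, C13), 1 (C1, C2, C9, C10, C14) and 7 (C3, C4, C5, C6, C15). Three C–C bonds join them (C8–C9, C5–C10, C6–C7).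

## Roads not taken

**Alternative 1:** (the most obvious) Keep the six-membered ring from the start and cut C10–C1, C5–C4 and C7–C11 from a cyclohexenone. The forward key step is a copper-mediated 1,4-addition of a vinyl nucleophile to enone A1 to give ketone A2 with the quaternary C10. Enolate chemistry at both α-carbons of the C6 ketone, reduction, lactonisation and α-methylenation would follow. The chosen plan is better for three reasons:
- Organocopper reagents add anti to the silyloxy group of A1, but A2 needs vinyl syn to O8, so the substrate works against the step.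
- The C5 enolate is neopentylic, and there is no good electrophile for a 3-hydroxyprop-1-en-2-yl cation, so C4 would need an aldol/dehydration or acylation/olefination detour.
- C5, C6 and C7 would each be set in a separate operation and the lactone methylene added last, in well over twenty linear steps. The chosen plan sets C5/C10 in one step and C6/C7 in another.

**Alternative 2:** Cut C5–C10 in the retro-Cope sense and reconnect C2–C3, which leads to germacranolide A3. The forward key step is the thermal [3,3] shift of the ten-membered 1(10),4-diene, a transannular C5–C10 bond formation that would give 25 directly. A3 is an isomer of 25 with the same lactone, the same C6–C8 triad and the same acyl group, now inside a ten-membered ring with two ring alkenes of defined geometry, so it is harder to make than 25. The rearrangement is an equilibrium that needs roughly 200 °C, which the β-hydroxy ester and the methylene lactone tolerate poorly. The chosen plan uses the same [3,3] logic for C5–C10, but on acyclic ester 11 below 0 °C.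

**Alternative 3:** Cut C6–C7 and C12–O6 at once: intramolecular Barbier-type allylation of aldehyde A4, a (Z)-2-(bromomethyl)enoate, with zinc or CrCl2 (divalent chromium), the lactone closing spontaneously. The (Z)-bromide is the isomer that Morita–Baylis–Hillman chemistry provides. Its allylmetal reacts through a closed six-membered transition state with C8 axial, which leads to the cis-fused lactone, not the trans one. The silyloxy group on C8 is β to the metal-bearing allyl terminus and can be lost by elimination. A4 also costs several more steps than 15, because prenal delivers the prenyl terminus of 15 for free. The ene closure gives the trans fusion as a direct consequence of hydrogen transfer from the (E)-methyl through the O-equatorial chair.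

Key step: step 12

## Route

Step 1
Reactants: 1 methyl 3-methylbut-2-enoate
Product: 2 tert-butyl[(1-methoxy-3-methylbuta-1,3-dien-1-yl)oxy]dimethylsilane
Conditions: LiN(iPr)2, THF, −78 °C; then t-BuMe2SiCl, DMPU, −78 °C → rt; distillation
Reagents that add atoms: tert-butylchlorodimethylsilane, C[Si](C)(Cl)C(C)(C)C
Why: γ-Deprotonation of the senecioate gives the extended lithium dienolate, which is O-silylated to the silyl dienol ether, the standard donor for vinylogous Mukaiyama aldol reactions; no stereocentre is formed.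

Step 2
Reactants: 2 tert-butyl[(1-methoxy-3-methylbuta-1,3-dien-1-yl)oxy]dimethylsilane; 3 3-methylbut-2-enal
Product: 4 methyl (2E,5S)-5-hydroxy-3,7-dimethylocta-2,6-dienoate
Conditions: SiCl4 (1.1 equiv), (S,S)-bisphosphoramide catalyst [pentane-1,5-diylbis(methylimino)-linked bis(3,5-dimethyl-4-oxo-3,5-dihydro-4λ5-dinaphtho[2,1-d:1',2'-f][1,3,2]diazaphosphepine) from (S)-N,N'-dimethyl-1,1'-binaphthyl-2,2'-diamine] (5 mol %), iPr2NEt (10 mol %), CH2Cl2, −78 °C; aq KF/NaHCO3
Reagents that add atoms: none
Why: Catalytic enantioselective vinylogous Mukaiyama aldol addition with Lewis-base-activated SiCl4; the dienol ether reacts at its γ-carbon and should give the (E)-δ-hydroxy enoate, which forms C8–C9. The chiral phosphoramide-bound silicon cation is expected to direct attack to the Si face of the enal, which sets C8 as S.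

Step 3
Reactants: 4 methyl (2E,5S)-5-hydroxy-3,7-dimethylocta-2,6-dienoate
Product: 5 methyl (2E,5S)-3,7-dimethyl-5-[(triethylsilyl)oxy]octa-2,6-dienoate
Conditions: Et3SiCl, imidazole, CH2Cl2, 0 °C
Reagents that add atoms: chlorotriethylsilane, CC[Si](Cl)(CC)CC
Why: Standard silylation; the triethylsilyl ether should survive hydride, enolisation and Lewis acid at low temperature, and can later be removed in the presence of a tert-butyldiphenylsilyl ether.

Step 4
Reactants: 5 methyl (2E,5S)-3,7-dimethyl-5-[(triethylsilyl)oxy]octa-2,6-dienoate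
Product: 6 (2E,5S)-3,7-dimethyl-5-[(triethylsilyl)oxy]octa-2,6-dien-1-ol
Conditions: iBu2AlH (2.2 equiv), CH2Cl2, −78 °C; Rochelle salt
Reagents that add atoms: none
Why: 1,2-Reduction of the enoate to the (E)-allylic alcohol; alkene geometry and C8 are untouched.

Step 5
Reactants: 7 4-methoxy-2-methylidene-4-oxobutanoic acid (itaconic acid 4-methyl ester)
Product: 8 methyl 3-(hydroxymethyl)but-3-enoate
Conditions: BH3·SMe2 (1.1 equiv), THF, −10 → 0 °C; MeOH quench
Reagents that add atoms: none
Why: Borane reduces the free carboxylic acid (via the acyloxyborane) much faster than the methyl ester, and faster than it hydroborates the electron-poor 1,1-disubstituted alkene; this turns C15 into the allylic CH2OH and leaves C6 as the ester.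

Step 6
Reactants: 8 methyl 3-(hydroxymethyl)but-3-enoate
Product: 9 methyl 3-{[(tert-butyldiphenylsilyl)oxy]methyl}but-3-enoate
Conditions: t-BuPh2SiCl, imidazole, CH2Cl2, 0 °C
Reagents that add atoms: tert-butylchlorodiphenylsilane, CC(C)(C)[Si](Cl)(c1ccccc1)c1ccccc1
Why: Immediate silylation stops lactonisation of the γ-hydroxy ester; the tert-butyldiphenylsilyl ether is meant to last until the final step.

Step 7
Reactants: 9 methyl 3-{[(tert-butyldiphenylsilyl)oxy]methyl}but-3-enoate
Product: 10 3-{[(tert-butyldiphenylsilyl)oxy]methyl}but-3-enoic acid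
Conditions: LiOH, THF/H2O (3:1), 0 °C; 1 M HCl to pH 4
Reagents that add atoms: lithium hydroxide, [Li+].[OH-]
Why: Saponification; at 0 °C acyl–oxygen cleavage should outrun α-deprotonation, so the double bond stays out of conjugation.

Step 8
Reactants: 6 (2E,5S)-3,7-dimethyl-5-[(triethylsilyl)oxy]octa-2,6-dien-1-ol; 10 3-{[(tert-butyldiphenylsilyl)oxy]methyl}but-3-enoic acid
Product: 11 (2E,5S)-3,7-dimethyl-5-[(triethylsilyl)oxy]octa-2,6-dien-1-yl 3-{[(tert-butyldiphenylsilyl)oxy]methyl}but-3-enoate
Conditions: EDC·HCl, DMAP (10 mol %), CH2Cl2, 0 °C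
Reagents that add atoms: none
Why: Steglich-type carbodiimide esterification; low temperature and little DMAP limit ketene formation and double-bond migration of the β,γ-unsaturated acid.

Step 9
Reactants: 11 (2E,5S)-3,7-dimethyl-5-[(triethylsilyl)oxy]octa-2,6-dien-1-yl 3-{[(tert-butyldiphenylsilyl)oxy]methyl}but-3-enoate
Product: 13 (2R,3S,5S)-2-{3-[(tert-butyldiphenylsilyl)oxy]prop-1-en-2-yl}-3-ethenyl-3,7-dimethyl-5-[(triethylsilyl)oxy]oct-6-enoic acid, via boron ketene acetal 12 (not isolated)
Conditions: (R,R)-2-bromo-4,5-diphenyl-1,3-bis{[3,5-bis(trifluoromethyl)phenyl]sulfonyl}-1,3,2-diazaborolidine (1.2 equiv), Et3N, toluene/hexane, −78 °C, then −20 °C; pH 4 buffer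
Reagents that add atoms: none
Why: Enantioselective Ireland–Claisen rearrangement of a boron ester enolate, which forms C5–C10 and creates the vinyl group. Et3N in toluene/hexane should give enolate 12 with C4 cis to the allyloxy oxygen; the chair transition state with the (E)-trisubstituted alkene (C9 equatorial, C14 axial) then fixes the C5/C10 relationship. The C2-symmetric sulfonamide ligand on boron shields one enolate face and so sets both centres absolutely (C5 R, C10 S); the remote C8 centre is not expected to interfere.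

Step 10
Reactants: 13 (2R,3S,5S)-2-{3-[(tert-butyldiphenylsilyl)oxy]prop-1-en-2-yl}-3-ethenyl-3,7-dimethyl-5-[(triethylsilyl)oxy]oct-6-enoic acid
Product: 14 (2R,3S,5S)-2-{3-[(tert-butyldiphenylsilyl)oxy]prop-1-en-2-yl}-3-ethenyl-3,7-dimethyl-5-[(triethylsilyl)oxy]oct-6-en-1-ol
Conditions: LiAlH4, Et2O, 0 °C; aqueous NaOH work-up
Reagents that add atoms: none
Why: Hydride reduction of the acid to the primary alcohol; no stereocentre is touched and both silyl ethers should survive.

Step 11
Reactants: 14 (2R,3S,5S)-2-{3-[(tert-butyldiphenylsilyl)oxy]prop-1-en-2-yl}-3-ethenyl-3,7-dimethyl-5-[(triethylsilyl)oxy]oct-6-en-1-ol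
Product: 15 (2R,3S,5S)-2-{3-[(tert-butyldiphenylsilyl)oxy]prop-1-en-2-yl}-3-ethenyl-3,7-dimethyl-5-[(triethylsilyl)oxy]oct-6-enal
Conditions: Dess–Martin periodinane, NaHCO3, CH2Cl2, 0 °C; used at once
Reagents that add atoms: none
Why: Buffered, non-basic oxidation of the primary alcohol; these conditions are chosen to avoid epimerisation at C5 and migration of the C3=C4 double bond into conjugation.

Step 12
Reactants: 15 (2R,3S,5S)-2-{3-[(tert-butyldiphenylsilyl)oxy]prop-1-en-2-yl}-3-ethenyl-3,7-dimethyl-5-[(triethylsilyl)oxy]oct-6-enal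
Product: 16 (1R,2R,3S,5S,6S)-2-{3-[(tert-butyldiphenylsilyl)oxy]prop-1-en-2-yl}-3-ethenyl-3-methyl-6-(prop-1-en-2-yl)-5-[(triethylsilyl)oxy]cyclohexan-1-ol
Conditions: Me2AlCl (1.2 equiv), CH2Cl2, −78 → −40 °C; aq NaHCO3/Rochelle salt
Reagents that add atoms: none
Why: Type-1 intramolecular carbonyl-ene reaction, the citronellal-to-isopulegol cyclisation: Me2AlCl activates the aldehyde, C6 bonds to C7 of the trisubstituted alkene while a hydrogen of the (E)-methyl on C11 passes to the carbonyl oxygen, which leaves the C11=C13 methylidene. Ring C5–C6–C7–C8–C9–C10 closes in the 6-exo mode with respect to the alkene (C11 stays outside the ring) through a chair in which the C5 side chain, the C10 vinyl group and the C8 silyloxy group are equatorial and only C14 is axial; the flipped chair would put all three axial. C7 is set by this chair: the isopropylidene unit takes the equatorial position, and allylic 1,3-strain with the (Z)-methyl holds H8 in the alkene plane and the C8–O bond anti to the forming bond, so C11 ends trans to O8. C6 is set by the orientation of the complexed carbonyl: the equatorial position is preferred as in isopulegol and is reinforced here because an axial O–Al unit would be 1,3-diaxial to the C14 methyl, so O6 ends trans to C11, which is the later trans lactone fusion. The selectivity needed is chemoselectivity among three alkenes, and ring size secures it: bonding to C3 would give a four-membered ring, and the vinyl group has no allylic hydrogen and would require a secondary cation. The closest precedent is the Lewis-acid-promoted cyclisation of citronellal and its 3,3-disubstituted analogues to all-equatorial isopulegols; the allylic silyloxy group and the α-alkenyl aldehyde are the new elements. Me2AlCl is chosen because it removes the proton of the alcohol–Lewis acid complex as methane, which should suppress chloride capture of the Prins type and acid-induced ionisation of the allylic ether.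

Step 13
Reactants: 16 (1R,2R,3S,5S,6S)-2-{3-[(tert-butyldiphenylsilyl)oxy]prop-1-en-2-yl}-3-ethenyl-3-methyl-6-(prop-1-en-2-yl)-5-[(triethylsilyl)oxy]cyclohexan-1-ol
Product: 17 (1R,2R,3S,5S,6S)-2-{3-[(tert-butyldiphenylsilyl)oxy]prop-1-en-2-yl}-3-ethenyl-6-(3-hydroxyprop-1-en-2-yl)-3-methyl-5-[(triethylsilyl)oxy]cyclohexan-1-ol
Conditions: SeO2 (0.5 equiv), t-BuOOH (3 equiv, in decane), CH2Cl2, 0 °C → rt
Reagents that add atoms: selenium dioxide, O=[Se]=O; tert-butyl hydroperoxide, CC(C)(C)OO
Why: Allylic hydroxylation by ene reaction and [2,3]-shift; the isopropenyl group holds the only allylic methyl, the C3=C4 alkene is deactivated by its allylic silyloxy group, and the vinyl group has no allylic hydrogen. Any hydroxy enal from over-oxidation converges in step 14.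

Step 14
Reactants: 17 (1R,2R,3S,5S,6S)-2-{3-[(tert-butyldiphenylsilyl)oxy]prop-1-en-2-yl}-3-ethenyl-6-(3-hydroxyprop-1-en-2-yl)-3-methyl-5-[(triethylsilyl)oxy]cyclohexan-1-ol
Product: 19 (3aS,4S,6S,7R,7aR)-7-{3-[(tert-butyldiphenylsilyl)oxy]prop-1-en-2-yl}-6-ethenyl-6-methyl-3-methylidene-4-[(triethylsilyl)oxy]hexahydro-1-benzofuran-2(3H)-one, via lactol 18 (not isolated)
Conditions: MnO2 (activated, 20 equiv), CH2Cl2, rt
Reagents that add atoms: none
Why: Oxidative lactonisation of a 2-methylidene-1,4-diol: MnO2 oxidises only the allylic primary alcohol, the enal is trapped by the C6 hydroxyl as lactol 18, and the lactol is oxidised on to the lactone. O8 is silylated, so only the 6,12-lactone can form; the trans fusion is inherited from step 12.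

Step 15
Reactants: 19 (3aS,4S,6S,7R,7aR)-7-{3-[(tert-butyldiphenylsilyl)oxy]prop-1-en-2-yl}-6-ethenyl-6-methyl-3-methylidene-4-[(triethylsilyl)oxy]hexahydro-1-benzofuran-2(3H)-one
Product: 20 (3aR,4S,6S,7R,7aR)-7-{3-[(tert-butyldiphenylsilyl)oxy]prop-1-en-2-yl}-6-ethenyl-4-hydroxy-6-methyl-3-methylidenehexahydro-1-benzofuran-2(3H)-one
Conditions: PPTS, MeOH/CH2Cl2, rt
Reagents that add atoms: none
Why: Acid-catalysed methanolysis should cleave the triethylsilyl ether far faster than the primary tert-butyldiphenylsilyl ether, and mild acid does not touch the methylene lactone. The descriptor at C3a changes only because the priorities change.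

Step 16
Reactants: 21 methyl (2R)-3-hydroxy-2-methylpropanoate
Product: 22 methyl (2R)-3-[(tert-butyldiphenylsilyl)oxy]-2-methylpropanoate
Conditions: t-BuPh2SiCl, imidazole, DMF, rt
Reagents that add atoms: tert-butylchlorodiphenylsilane, CC(C)(C)[Si](Cl)(c1ccccc1)c1ccccc1
Why: Standard silylation of the Roche ester; the stereocentre comes from the chiral pool.

Step 17
Reactants: 22 methyl (2R)-3-[(tert-butyldiphenylsilyl)oxy]-2-methylpropanoate
Product: 23 (2R)-3-[(tert-butyldiphenylsilyl)oxy]-2-methylpropanoic acid
Conditions: LiOH, THF/MeOH/H2O, 0 °C → rt; 1 M HCl to pH 4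
Reagents that add atoms: lithium hydroxide, [Li+].[OH-]
Why: Saponification; hydrolysis is expected to be faster than enolisation, and the silyloxy group is a poor leaving group, so the α-centre should be kept.

Step 18
Reactants: 20 (3aR,4S,6S,7R,7aR)-7-{3-[(tert-butyldiphenylsilyl)oxy]prop-1-en-2-yl}-6-ethenyl-4-hydroxy-6-methyl-3-methylidenehexahydro-1-benzofuran-2(3H)-one; 23 (2R)-3-[(tert-butyldiphenylsilyl)oxy]-2-methylpropanoic acid
Product: 24 (3aR,4S,6S,7R,7aR)-7-{3-[(tert-butyldiphenylsilyl)oxy]prop-1-en-2-yl}-6-ethenyl-6-methyl-3-methylidene-2-oxooctahydro-1-benzofuran-4-yl (2R)-3-[(tert-butyldiphenylsilyl)oxy]-2-methylpropanoate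
Conditions: EDC·HCl, DMAP (0.3 equiv), CH2Cl2, 0 °C → rt
Reagents that add atoms: none
Why: Steglich esterification of the equatorial C8 alcohol with retention at C8 (acyl transfer to oxygen); nothing in the mixture is basic enough to epimerise the acid or add irreversibly to the methylene lactone.

Step 19
Reactants: 24 (3aR,4S,6S,7R,7aR)-7-{3-[(tert-butyldiphenylsilyl)oxy]prop-1-en-2-yl}-6-ethenyl-6-methyl-3-methylidene-2-oxooctahydro-1-benzofuran-4-yl (2R)-3-[(tert-butyldiphenylsilyl)oxy]-2-methylpropanoate
Product: 25 (3aR,4S,6S,7R,7aR)-6-ethenyl-7-(3-hydroxyprop-1-en-2-yl)-6-methyl-3-methylidene-2-oxooctahydro-1-benzofuran-4-yl (2R)-3-hydroxy-2-methylpropanoate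
Conditions: HF·pyridine, pyridine, THF, 0 °C → rt
Reagents that add atoms: none
Why: Fluoride cleavage of both primary silyl ethers under buffered, weakly acidic conditions, which avoid acyl shift, β-elimination of the hydroxy ester and conjugate addition to the lactone.

## Compound list

1 | methyl 3-methylbut-2-enoate | COC(=O)C=C(C)C | starting material
2 | tert-butyl[(1-methoxy-3-methylbuta-1,3-dien-1-yl)oxy]dimethylsilane | C=C(C)C=C(OC)O[Si](C)(C)C(C)(C)C | intermediate
3 | 3-methylbut-2-enal | CC(C)=CC=O | starting material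
4 | methyl (2E,5S)-5-hydroxy-3,7-dimethylocta-2,6-dienoate | COC(=O)/C=C(\C)C[C@H](O)C=C(C)C | intermediate
5 | methyl (2E,5S)-3,7-dimethyl-5-[(triethylsilyl)oxy]octa-2,6-dienoate | COC(=O)/C=C(\C)C[C@H](O[Si](CC)(CC)CC)C=C(C)C | intermediate
6 | (2E,5S)-3,7-dimethyl-5-[(triethylsilyl)oxy]octa-2,6-dien-1-ol | OC/C=C(\C)C[C@H](O[Si](CC)(CC)CC)C=C(C)C | intermediate
7 | 4-methoxy-2-methylidene-4-oxobutanoic acid | COC(=O)CC(=C)C(=O)O | starting material
8 | methyl 3-(hydroxymethyl)but-3-enoate | COC(=O)CC(=C)CO | intermediate
9 | methyl 3-{[(tert-butyldiphenylsilyl)oxy]methyl}but-3-enoate | COC(=O)CC(=C)CO[Si](c1ccccc1)(c1ccccc1)C(C)(C)C | intermediate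
10 | 3-{[(tert-butyldiphenylsilyl)oxy]methyl}but-3-enoic acid | OC(=O)CC(=C)CO[Si](c1ccccc1)(c1ccccc1)C(C)(C)C | intermediate
11 | (2E,5S)-3,7-dimethyl-5-[(triethylsilyl)oxy]octa-2,6-dien-1-yl 3-{[(tert-butyldiphenylsilyl)oxy]methyl}but-3-enoate | C=C(CO[Si](c1ccccc1)(c1ccccc1)C(C)(C)C)CC(=O)OC/C=C(\C)C[C@H](O[Si](CC)(CC)CC)C=C(C)C | intermediate
12 | boron ketene acetal of 11 with the (R,R)-diazaborolidine, C4 cis to the allyloxy oxygen (not isolated) | C=C(CO[Si](c1ccccc1)(c1ccccc1)C(C)(C)C)/C=C(\OC/C=C(\C)C[C@H](O[Si](CC)(CC)CC)C=C(C)C)OB1N([C@H](c2ccccc2)[C@@H](c2ccccc2)N1S(=O)(=O)c1cc(cc(c1)C(F)(F)F)C(F)(F)F)S(=O)(=O)c1cc(cc(c1)C(F)(F)F)C(F)(F)F | intermediate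
13 | (2R,3S,5S)-2-{3-[(tert-butyldiphenylsilyl)oxy]prop-1-en-2-yl}-3-ethenyl-3,7-dimethyl-5-[(triethylsilyl)oxy]oct-6-enoic acid | OC(=O)[C@@H](C(=C)CO[Si](c1ccccc1)(c1ccccc1)C(C)(C)C)[C@](C)(C=C)C[C@H](O[Si](CC)(CC)CC)C=C(C)C | intermediate
14 | (2R,3S,5S)-2-{3-[(tert-butyldiphenylsilyl)oxy]prop-1-en-2-yl}-3-ethenyl-3,7-dimethyl-5-[(triethylsilyl)oxy]oct-6-en-1-ol | OC[C@@H](C(=C)CO[Si](c1ccccc1)(c1ccccc1)C(C)(C)C)[C@](C)(C=C)C[C@H](O[Si](CC)(CC)CC)C=C(C)C | intermediate
15 | (2R,3S,5S)-2-{3-[(tert-butyldiphenylsilyl)oxy]prop-1-en-2-yl}-3-ethenyl-3,7-dimethyl-5-[(triethylsilyl)oxy]oct-6-enal | O=C[C@@H](C(=C)CO[Si](c1ccccc1)(c1ccccc1)C(C)(C)C)[C@](C)(C=C)C[C@H](O[Si](CC)(CC)CC)C=C(C)C | intermediate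
16 | (1R,2R,3S,5S,6S)-2-{3-[(tert-butyldiphenylsilyl)oxy]prop-1-en-2-yl}-3-ethenyl-3-methyl-6-(prop-1-en-2-yl)-5-[(triethylsilyl)oxy]cyclohexan-1-ol | C=C[C@]1(C)C[C@H](O[Si](CC)(CC)CC)[C@@H](C(C)=C)[C@H](O)[C@H]1C(=C)CO[Si](c1ccccc1)(c1ccccc1)C(C)(C)C | intermediate
17 | (1R,2R,3S,5S,6S)-2-{3-[(tert-butyldiphenylsilyl)oxy]prop-1-en-2-yl}-3-ethenyl-6-(3-hydroxyprop-1-en-2-yl)-3-methyl-5-[(triethylsilyl)oxy]cyclohexan-1-ol | C=C[C@]1(C)C[C@H](O[Si](CC)(CC)CC)[C@@H](C(=C)CO)[C@H](O)[C@H]1C(=C)CO[Si](c1ccccc1)(c1ccccc1)C(C)(C)C | intermediate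
18 | lactol of the C12 aldehyde with O6, anomeric centre undefined (not isolated) | C=C[C@]1(C)C[C@H](O[Si](CC)(CC)CC)[C@H]2C(=C)C(O)O[C@@H]2[C@H]1C(=C)CO[Si](c1ccccc1)(c1ccccc1)C(C)(C)C | intermediate
19 | (3aS,4S,6S,7R,7aR)-7-{3-[(tert-butyldiphenylsilyl)oxy]prop-1-en-2-yl}-6-ethenyl-6-methyl-3-methylidene-4-[(triethylsilyl)oxy]hexahydro-1-benzofuran-2(3H)-one | C=C[C@]1(C)C[C@H](O[Si](CC)(CC)CC)[C@H]2C(=C)C(=O)O[C@@H]2[C@H]1C(=C)CO[Si](c1ccccc1)(c1ccccc1)C(C)(C)C | intermediate
20 | (3aR,4S,6S,7R,7aR)-7-{3-[(tert-butyldiphenylsilyl)oxy]prop-1-en-2-yl}-6-ethenyl-4-hydroxy-6-methyl-3-methylidenehexahydro-1-benzofuran-2(3H)-one | C=C[C@]1(C)C[C@H](O)[C@H]2C(=C)C(=O)O[C@@H]2[C@H]1C(=C)CO[Si](c1ccccc1)(c1ccccc1)C(C)(C)C | intermediate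
21 | methyl (2R)-3-hydroxy-2-methylpropanoate | COC(=O)[C@H](C)CO | starting material
22 | methyl (2R)-3-[(tert-butyldiphenylsilyl)oxy]-2-methylpropanoate | COC(=O)[C@H](C)CO[Si](c1ccccc1)(c1ccccc1)C(C)(C)C | intermediate
23 | (2R)-3-[(tert-butyldiphenylsilyl)oxy]-2-methylpropanoic acid | OC(=O)[C@H](C)CO[Si](c1ccccc1)(c1ccccc1)C(C)(C)C | intermediate
24 | (3aR,4S,6S,7R,7aR)-7-{3-[(tert-butyldiphenylsilyl)oxy]prop-1-en-2-yl}-6-ethenyl-6-methyl-3-methylidene-2-oxooctahydro-1-benzofuran-4-yl (2R)-3-[(tert-butyldiphenylsilyl)oxy]-2-methylpropanoate | C=C[C@]1(C)C[C@H](OC(=O)[C@H](C)CO[Si](c3ccccc3)(c3ccccc3)C(C)(C)C)[C@H]2C(=C)C(=O)O[C@@H]2[C@H]1C(=C)CO[Si](c1ccccc1)(c1ccccc1)C(C)(C)C | intermediate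
25 | (3aR,4S,6S,7R,7aR)-6-ethenyl-7-(3-hydroxyprop-1-en-2-yl)-6-methyl-3-methylidene-2-oxooctahydro-1-benzofuran-4-yl (2R)-3-hydroxy-2-methylpropanoate | C=C[C@]1(C)C[C@H](OC(=O)[C@H](C)CO)[C@H]2C(=C)C(=O)O[C@@H]2[C@H]1C(=C)CO | target

## Step count and least certain steps

Total: 19 steps. Longest linear sequence: 14 steps (steps 1–4, 8–15, 18, 19, from 1).

**Step 12 (key step).** The most likely failure is loss of the C5 configuration, by enolisation or double-bond migration of the β,γ-unsaturated aldehyde on the Lewis acid before the ring closes, or ionisation of the allylic C8 silyl ether. Closure through the O-axial chair is less likely. The fallback closes the same C6–C7 bond from the acid oxidation level and sets C6 afterwards. Acid 13 is converted with oxalyl chloride into the (2R,3S,5S)-acid chloride F1. With SnCl4 in CH2Cl2 at −78 °C, F1 should acylate the prenyl alkene intramolecularly with loss of a methyl proton (acyl-ene reaction) to give the (2R,3S,5S,6R)-cyclohexanone F2. In F2 the all-equatorial arrangement at C5 and C7 is the stable one. F2 is reduced at once, before the isopropenyl group can move into conjugation, under equilibrating conditions (SmI2, i-PrOH, THF), which should give the equatorial alcohol 16, where the route is rejoined.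

**Step 9.** The most likely failure is insufficient facial discrimination by the boron controller on a dienolate that carries a bulky silyloxymethyl group, or a sluggish rearrangement at −20 °C with slow Lewis-acid attack on the silyl ethers. The fallback replaces reagent control by separation, using C8 as a built-in resolving centre. Ester 11 is enolised with LiN(iPr)2 and Me3SiCl/Et3N in THF at −78 °C to the silyl ketene acetal F3 (same enolate geometry), which rearranges on warming. After hydrolysis this should give acid 13 together with its (2S,3R,5S)-isomer F4, which are diastereomers because C8 is already resolved. They are separated by chromatography at the acid stage or after step 12, where only the aldehyde from 13 can close through an all-equatorial chair. The route is rejoined at 13, at the cost of up to half of the material.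

**Step 13.** The most likely failure is loss of site selectivity (hydroxylation at the C7 methine to a tertiary alcohol, or attack on the C3=C4 alkene) together with over-oxidation. The fallback functionalises the methyl group through the neighbouring hydroxyl. Ene-type chlorination of 16 with Ca(OCl)2/CO2 in CH2Cl2–H2O should give the allylic chloride F5. NaH in THF closes the C6 alkoxide onto the chloromethyl group (5-exo-tet) to the 3-methylideneoxolane F6. CrO3·3,5-dimethylpyrazole in CH2Cl2 at −20 °C then oxidises the allylic ether methylene to the lactone 19, where the route is rejoined.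

**Step 2.** The most likely failure is lower enantioselectivity, or competing α-attack, with the β,β-disubstituted enal. The fallback sets C8 by reduction instead of by C–C bond formation. Dienolate 2 and aldehyde 3 are joined with BF3·OEt2 (achiral Mukaiyama conditions) to the racemic hydroxy ester F7. Dess–Martin oxidation gives the enone F8. Corey–Bakshi–Shibata reduction with (R)-1-methyl-3,3-diphenyltetrahydro-1H,3H-pyrrolo[1,2-c][1,3,2]oxazaborole and catecholborane at −78 °C should return 4, where the route is rejoined.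

## Further compounds

F1 | step 12 | (2R,3S,5S)-2-{3-[(tert-butyldiphenylsilyl)oxy]prop-1-en-2-yl}-3-ethenyl-3,7-dimethyl-5-[(triethylsilyl)oxy]oct-6-enoyl chloride | ClC(=O)[C@@H](C(=C)CO[Si](c1ccccc1)(c1ccccc1)C(C)(C)C)[C@](C)(C=C)C[C@H](O[Si](CC)(CC)CC)C=C(C)C
F2 | step 12 | (2R,3S,5S,6R)-2-{3-[(tert-butyldiphenylsilyl)oxy]prop-1-en-2-yl}-3-ethenyl-3-methyl-6-(prop-1-en-2-yl)-5-[(triethylsilyl)oxy]cyclohexan-1-one | C=C[C@]1(C)C[C@H](O[Si](CC)(CC)CC)[C@@H](C(C)=C)C(=O)[C@H]1C(=C)CO[Si](c1ccccc1)(c1ccccc1)C(C)(C)C
F3 | step 9 | trimethylsilyl ketene acetal of 11, C4 cis to the allyloxy oxygen | C=C(CO[Si](c1ccccc1)(c1ccccc1)C(C)(C)C)/C=C(\OC/C=C(\C)C[C@H](O[Si](CC)(CC)CC)C=C(C)C)O[Si](C)(C)C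
F4 | step 9 | (2S,3R,5S)-2-{3-[(tert-butyldiphenylsilyl)oxy]prop-1-en-2-yl}-3-ethenyl-3,7-dimethyl-5-[(triethylsilyl)oxy]oct-6-enoic acid | OC(=O)[C@H](C(=C)CO[Si](c1ccccc1)(c1ccccc1)C(C)(C)C)[C@@](C)(C=C)C[C@H](O[Si](CC)(CC)CC)C=C(C)C
F5 | step 13 | (1R,2R,3S,5S,6S)-2-{3-[(tert-butyldiphenylsilyl)oxy]prop-1-en-2-yl}-6-(3-chloroprop-1-en-2-yl)-3-ethenyl-3-methyl-5-[(triethylsilyl)oxy]cyclohexan-1-ol | C=C[C@]1(C)C[C@H](O[Si](CC)(CC)CC)[C@@H](C(=C)CCl)[C@H](O)[C@H]1C(=C)CO[Si](c1ccccc1)(c1ccccc1)C(C)(C)C
F6 | step 13 | (3aS,4S,6S,7R,7aR)-7-{3-[(tert-butyldiphenylsilyl)oxy]prop-1-en-2-yl}-6-ethenyl-6-methyl-3-methylidene-4-[(triethylsilyl)oxy]octahydro-1-benzofuran | C=C[C@]1(C)C[C@H](O[Si](CC)(CC)CC)[C@H]2C(=C)CO[C@@H]2[C@H]1C(=C)CO[Si](c1ccccc1)(c1ccccc1)C(C)(C)C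
F7 | step 2 | methyl (2E)-5-hydroxy-3,7-dimethylocta-2,6-dienoate, racemic | COC(=O)/C=C(\C)CC(O)C=C(C)C
F8 | step 2 | methyl (2E)-3,7-dimethyl-5-oxoocta-2,6-dienoate | COC(=O)/C=C(\C)CC(=O)C=C(C)C
A1 | alternative 1 | (5S)-5-[(tert-butyldimethylsilyl)oxy]-3-methylcyclohex-2-en-1-one | CC1=CC(=O)C[C@@H](O[Si](C)(C)C(C)(C)C)C1
A2 | alternative 1 | (3R,5S)-5-[(tert-butyldimethylsilyl)oxy]-3-ethenyl-3-methylcyclohexan-1-one | O=C1C[C@](C)(C=C)C[C@H](O[Si](C)(C)C(C)(C)C)C1
A3 | alternative 2 | (3aR,4S,6E,10Z,11aR)-10-(hydroxymethyl)-6-methyl-3-methylidene-2-oxo-2,3,3a,4,5,8,9,11a-octahydrocyclodeca[b]furan-4-yl (2R)-3-hydroxy-2-methylpropanoate | C/C1=C\CC/C(CO)=C/[C@H]2OC(=O)C(=C)[C@@H]2[C@@H](OC(=O)[C@H](C)CO)C1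
A4 | alternative 3 | methyl (2Z,4S,6S,7R)-2-(bromomethyl)-7-{3-[(tert-butyldiphenylsilyl)oxy]prop-1-en-2-yl}-6-ethenyl-6-methyl-8-oxo-4-[(triethylsilyl)oxy]oct-2-enoate | O=C[C@@H](C(=C)CO[Si](c1ccccc1)(c1ccccc1)C(C)(C)C)[C@](C)(C=C)C[C@H](O[Si](CC)(CC)CC)/C=C(\CBr)C(=O)OC
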